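**Plan**

1. Retrosynthesis cuts three bonds: the ring C–CO2H bond, the ring C–CH3 bond (both back to C–H of a 5-alkylresorcinol dimethyl ether), and the side-chain C2′–C3′ bond (CH2–CH2, counted from the benzene ring).
2. Enabling feature: C2′ and C3′ are both unbranched, unactivated CH2 groups, so each can arise as a primary radical from a carboxyl group. The ring half is then a hydrocinnamic acid on a 3,5-dioxygenated benzene ring (1), and the chain half is natural iso-C14 acid 3, whose isopropyl terminus is bought, not built.
3. Forward: both acids become N-hydroxyphthalimide esters, and a nickel-electrocatalytic doubly decarboxylative C(sp3)–C(sp3) coupling joins the complete C15 chain to the arene in one event. The two CO2 units are the only helpers and leave in that same step.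
4. The benzene ring is present from the start. The two ring carbons flanking the chain are each para to one OMe and ortho to the other, so CH3 (Vilsmeier formylation, hydrogenolysis) and CO2H (second Vilsmeier formylation, Pinnick oxidation) enter there by innate reactivity; BBr3 then frees both phenols.
5. Stereochemistry: the target has no stereocentre and no stereogenic double bond, so nothing has to be set. Remark on the chemistry: "single enantiomer" is taken to mean this one achiral compound.

Key step: step 3

**Route**

Step 1
Reactants: 1 3-(3,5-dimethoxyphenyl)propanoic acid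
Product: 2 1,3-dioxoisoindolin-2-yl 3-(3,5-dimethoxyphenyl)propanoate
Conditions: NHPI (1.1 equiv), DIC (1.1 equiv), DMAP (10 mol%), CH2Cl2, rt
Reagents that add atoms: N-hydroxyphthalimide, O=C1c2ccccc2C(=O)N1O
Why: Carbodiimide (Steglich-type) esterification, in which DIC activates the acid as an O-acylisourea that DMAP passes on to the N–OH group, and nothing else in 1 is nucleophilic or base-sensitive.

Step 2
Reactants: 3 12-methyltridecanoic acid
Product: 4 1,3-dioxoisoindolin-2-yl 12-methyltridecanoate
Conditions: NHPI (1.1 equiv), DIC (1.1 equiv), DMAP (10 mol%), CH2Cl2, rt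
Reagents that add atoms: N-hydroxyphthalimide, O=C1c2ccccc2C(=O)N1O
Why: The same carbodiimide esterification on an unfunctionalised fatty acid should give the crystalline redox-active ester without complication.

Step 3
Reactants: 2 1,3-dioxoisoindolin-2-yl 3-(3,5-dimethoxyphenyl)propanoate (3 equiv); 4 1,3-dioxoisoindolin-2-yl 12-methyltridecanoate (1 equiv)
Product: 5 1,3-dimethoxy-5-(13-methyltetradecyl)benzene
Conditions: NiCl2·6H2O (20 mol%), 2,2′:6′,2″-terpyridine (20 mol%), AgNO3 (0.3 equiv), NaI, NMP, Mg(+)/RVC(−), constant current, undivided cell, rt
Reagents that add atoms: none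
Why: Cathodically generated low-valent nickel–terpyridine transfers an electron to each N-acyloxyphthalimide, which fragments to phthalimide anion, CO2 and a primary alkyl radical (ArCH2CH2• from 2, (CH3)2CH(CH2)10CH2• from 4); both radicals are captured at nickel and the dialkylnickel(III) species reductively eliminates the new C2′–C3′ bond, with the Mg anode supplying the electrons and the silver-coated cathode keeping the esters from direct reduction. The closest known reaction type is the Ni-electrocatalytic doubly decarboxylative C(sp3)–C(sp3) coupling of two redox-active esters, which is established for pairs of primary alkyl partners. No ring is closed and no stereocentre is formed. The step needs cross-coupling over homo-coupling, which for two primary radicals is only statistical, so the cheaper ester 2 is used in excess, and the single dimethoxyphenyl group places 5 between the hydrocarbon dimer of 4 and the tetramethoxy dimer of 2 in polarity for separation. It also needs chemoselectivity for the two N–O esters, which the wholly reductive regime secures: the electron-rich 3,5-dimethoxyphenyl ring that an anodic Kolbe coupling would oxidise is not touched, and neither radical is benzylic, branched or β-heteroatom-substituted, so no rearrangement or elimination should compete.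

Step 4
Reactants: 5 1,3-dimethoxy-5-(13-methyltetradecyl)benzene
Product: 7 2,4-dimethoxy-6-(13-methyltetradecyl)benzaldehyde, via iminium chloride 6 (not isolated)
Conditions: POCl3 (1.5 equiv), DMF/ClCH2CH2Cl, 0 → 70 °C; then H2O
Reagents that add atoms: N,N-dimethylformamide, CN(C)C=O; water, O
Why: Vilsmeier–Haack formylation, in which the chloroiminium electrophile should attack a ring carbon next to the chain (para to one OMe, ortho to the other) in preference to the crowded carbon between the two OMe groups, and the two chain-flanking carbons are equivalent so only one such aldehyde can form.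

Step 5
Reactants: 7 2,4-dimethoxy-6-(13-methyltetradecyl)benzaldehyde
Product: 9 1,5-dimethoxy-2-methyl-3-(13-methyltetradecyl)benzene, via benzylic alcohol 8 (not isolated)
Conditions: H2 (3 atm), 10% Pd/C, EtOAc/AcOH, cat. HClO4, rt
Reagents that add atoms: none
Why: Catalytic hydrogenation followed by acid-assisted benzylic hydrogenolysis, since the C–O bond of alcohol 8 is activated by the ortho and para methoxy groups while aryl methyl ethers and the saturated chain are inert on Pd.

Step 6
Reactants: 9 1,5-dimethoxy-2-methyl-3-(13-methyltetradecyl)benzene
Product: 11 2,4-dimethoxy-5-methyl-6-(13-methyltetradecyl)benzaldehyde, via iminium chloride 10 (not isolated)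
Conditions: POCl3 (2 equiv), DMF/ClCH2CH2Cl, 0 → 80 °C; then H2O
Reagents that add atoms: N,N-dimethylformamide, CN(C)C=O; water, O
Why: Second Vilsmeier–Haack formylation, where of the two free ring carbons the one flanked by the chain is again para to an OMe group and less hindered than the one between the two OMe groups, so the formyl group should enter at the future carboxyl position.

Step 7
Reactants: 11 2,4-dimethoxy-5-methyl-6-(13-methyltetradecyl)benzaldehyde
Product: 12 2,4-dimethoxy-5-methyl-6-(13-methyltetradecyl)benzoic acid
Conditions: NaClO2, NaH2PO4, 2-methyl-2-butene (excess), t-BuOH/THF/H2O, 0 °C → rt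
Reagents that add atoms: sodium chlorite, [Na+].[O-]Cl=O
Why: Pinnick oxidation should convert the hindered aryl aldehyde into the acid under buffered conditions, with 2-methyl-2-butene removing HOCl before it can chlorinate the activated ring carbon between the OMe groups.

Step 8
Reactants: 12 2,4-dimethoxy-5-methyl-6-(13-methyltetradecyl)benzoic acid
Product: 13 2,4-dihydroxy-5-methyl-6-(13-methyltetradecyl)benzoic acid
Conditions: BBr3 (5 equiv), CH2Cl2, −78 → 0 °C; then ice-water
Reagents that add atoms: none
Why: Lewis-acid ether cleavage, in which BBr3 coordinates each aryl methyl ether oxygen (the ortho one assisted by the carboxyl group) and bromide removes the methyl groups by SN2, and the cold aqueous work-up should release both phenols without heating the decarboxylation-prone β-resorcylic acid.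

**Compound list**

1 | 3-(3,5-dimethoxyphenyl)propanoic acid | COc1cc(OC)cc(CCC(=O)O)c1 | starting material
2 | 1,3-dioxoisoindolin-2-yl 3-(3,5-dimethoxyphenyl)propanoate | COc1cc(OC)cc(CCC(=O)ON2C(=O)c3ccccc3C2=O)c1 | intermediate
3 | 12-methyltridecanoic acid | CC(C)CCCCCCCCCCC(=O)O | starting material
4 | 1,3-dioxoisoindolin-2-yl 12-methyltridecanoate | CC(C)CCCCCCCCCCC(=O)ON1C(=O)c2ccccc2C1=O | intermediate
5 | 1,3-dimethoxy-5-(13-methyltetradecyl)benzene | COc1cc(OC)cc(CCCCCCCCCCCCC(C)C)c1 | intermediate
6 | N-{[2,4-dimethoxy-6-(13-methyltetradecyl)phenyl]methylidene}-N-methylmethanaminium chloride | C[N+](C)=Cc1c(OC)cc(OC)cc1CCCCCCCCCCCCC(C)C.[Cl-] | intermediate (not isolated)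
7 | 2,4-dimethoxy-6-(13-methyltetradecyl)benzaldehyde | O=Cc1c(OC)cc(OC)cc1CCCCCCCCCCCCC(C)C | intermediate
8 | [2,4-dimethoxy-6-(13-methyltetradecyl)phenyl]methanol | OCc1c(OC)cc(OC)cc1CCCCCCCCCCCCC(C)C | intermediate (not isolated)
9 | 1,5-dimethoxy-2-methyl-3-(13-methyltetradecyl)benzene | Cc1c(OC)cc(OC)cc1CCCCCCCCCCCCC(C)C | intermediate
10 | N-{[2,4-dimethoxy-5-methyl-6-(13-methyltetradecyl)phenyl]methylidene}-N-methylmethanaminium chloride | C[N+](C)=Cc1c(OC)cc(OC)c(C)c1CCCCCCCCCCCCC(C)C.[Cl-] | intermediate (not isolated)
11 | 2,4-dimethoxy-5-methyl-6-(13-methyltetradecyl)benzaldehyde | O=Cc1c(OC)cc(OC)c(C)c1CCCCCCCCCCCCC(C)C | intermediate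
12 | 2,4-dimethoxy-5-methyl-6-(13-methyltetradecyl)benzoic acid | OC(=O)c1c(OC)cc(OC)c(C)c1CCCCCCCCCCCCC(C)C | intermediate
13 | 2,4-dihydroxy-5-methyl-6-(13-methyltetradecyl)benzoic acid | Cc1c(O)cc(O)c(C(=O)O)c1CCCCCCCCCCCCC(C)C | target

**Step count and risks**

Total step count: 8. Longest linear sequence: 7 steps (1, 3, 4, 5, 6, 7, 8).

Step 3 (key coupling). The two primary radicals may pair mainly with their own kind, or the esters may be lost by premature reduction or hydrolysis before nickel captures the radicals. The fallback joins the chain by olefination one bond closer to the ring. It sets out from 3: reduction (LiAlH4, THF) should give 12-methyltridecan-1-ol F1, and Dess–Martin oxidation should give 12-methyltridecanal F2. Wittig reaction with the ylide from commercial (3,5-dimethoxybenzyl)triphenylphosphonium bromide (KOt-Bu, THF) should give 1,3-dimethoxy-5-(13-methyltetradec-1-en-1-yl)benzene F3 as an E/Z mixture. Hydrogenation (H2, Pd/C, EtOAc) converges both isomers and comes back to the route at 5.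

Step 6 (second formylation). The electrophile may attack between the two methoxy groups, or the hindered, lipophilic arene may react sluggishly. The fallback brings in the carboxyl carbon by chelation-controlled carboxylation of the free resorcinol. It sets out from 9: BBr3 (CH2Cl2, −78 °C → rt) should give 4-methyl-5-(13-methyltetradecyl)benzene-1,3-diol F4. Kolbe–Schmitt-type carboxylation with methyl magnesium carbonate (DMF, 120 °C, then cold dilute HCl) should place CO2H ortho to a phenol on the chain-flanked carbon, as in the carboxylation of 5-alkylresorcinols to 6-alkyl-β-resorcylic acids. It comes back to the route at 13.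

Step 8 (final demethylation). Protodecarboxylation of the electron-rich β-resorcylic acid under the acidic conditions, or incomplete cleavage of the hindered ether, may erode the product. The fallback changes the protecting groups so that the acid is unveiled under neutral hydrogenolysis. It sets out from 11: BBr3 should give 2,4-dihydroxy-5-methyl-6-(13-methyltetradecyl)benzaldehyde F5, which is not prone to decarboxylation. Benzylation (BnBr, K2CO3, DMF, 60 °C) should give 2,4-bis(benzyloxy)-5-methyl-6-(13-methyltetradecyl)benzaldehyde F6, and Pinnick oxidation should give 2,4-bis(benzyloxy)-5-methyl-6-(13-methyltetradecyl)benzoic acid F7. Hydrogenolysis (H2, Pd/C, EtOAc, rt) comes back to the route at 13.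

Further compounds
F1 | step 3 | 12-methyltridecan-1-ol | OCCCCCCCCCCCC(C)C
F2 | step 3 | 12-methyltridecanal | O=CCCCCCCCCCCC(C)C
F3 | step 3 | 1,3-dimethoxy-5-(13-methyltetradec-1-en-1-yl)benzene (E/Z mixture) | COc1cc(OC)cc(C=CCCCCCCCCCCC(C)C)c1
F4 | step 6 | 4-methyl-5-(13-methyltetradecyl)benzene-1,3-diol | Cc1c(O)cc(O)cc1CCCCCCCCCCCCC(C)C
F5 | step 8 | 2,4-dihydroxy-5-methyl-6-(13-methyltetradecyl)benzaldehyde | O=Cc1c(O)cc(O)c(C)c1CCCCCCCCCCCCC(C)C
F6 | step 8 | 2,4-bis(benzyloxy)-5-methyl-6-(13-methyltetradecyl)benzaldehyde | O=Cc1c(OCc2ccccc2)cc(OCc2ccccc2)c(C)c1CCCCCCCCCCCCC(C)C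
F7 | step 8 | 2,4-bis(benzyloxy)-5-methyl-6-(13-methyltetradecyl)benzoic acid | OC(=O)c1c(OCc2ccccc2)cc(OCc2ccccc2)c(C)c1CCCCCCCCCCCCC(C)C
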